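**Retrosynthetic overview**
1. Feature: in the carbocycle (ring B, C4a–C5–C6–C7–C8–C8a) fused to the γ-pyranone (ring A), O5, O6 and O7 lie on one face and the C8 chlorine on the other, so O7 and Cl8 are the two ends of an anti addition to a C7=C8 double bond with the oxygen handed over from O6.
2. Key disconnection: C7–O and C8–Cl are made together by chlorocyclisation of the O6 tert-butyl carbonate of 5,6-dihydrochromone 26 to cyclic carbonate 27; methanolysis then closes the 7,8-epoxide 29, fluoride frees O5 (30) and HCl reopens the epoxide at C8 to give target 31.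
3. Ring B is closed by ring-closing metathesis at C7=C8 (25 to 26); the C5–C6 bond and both carbinol centres come from one enantioselective anti-silyloxyallylboration of pyranone aldehyde 14 with boronate 18.
4. Ring A is built first, from acyl Meldrum's acid 5 and enamino ester 7, which puts the future C5 carbon on C4a and the alkenyl handle on C8a.
5. Ring order: ring A, ring B, temporary carbonate ring, transient epoxide; the phenol passes the chlorination as an aryl tert-butyl carbonate, and C8a carries propenyl in place of vinyl.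

Key step: step 16

Remark: (R)-TRIP is taken to direct allyl transfer to the re face of aldehyde 14, as it does with aryl aldehydes; if 14 responds in the opposite sense, the (S)-acid is used.

**Route**

Step 1
Reactants: 1 3-(3-hydroxy-4-methoxyphenyl)propanoic acid
Product: 3 3-[3-(tert-butyldimethylsilyloxy)-4-methoxyphenyl]propanoic acid, via silyl ester 2 (not isolated)
Conditions: TBSCl (2.4 equiv), imidazole, DMF, rt; then AcOH, THF/H2O, rt
Reagents that add atoms: tert-butyldimethylsilyl chloride, CC(C)(C)[Si](C)(C)Cl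
Why: Standard silylation of phenol and acid followed by selective hydrolysis of the labile silyl ester should leave only the aryl silyl ether.

Step 2
Reactants: 3 3-[3-(tert-butyldimethylsilyloxy)-4-methoxyphenyl]propanoic acid; 4 Meldrum's acid
Product: 5 5-{3-[3-(tert-butyldimethylsilyloxy)-4-methoxyphenyl]-1-hydroxypropylidene}-2,2-dimethyl-1,3-dioxane-4,6-dione
Conditions: DCC, DMAP, CH2Cl2, 0 °C → rt
Reagents that add atoms: none
Why: Carbodiimide-mediated C-acylation of Meldrum's acid (Oikawa–Yonemitsu type) should give the enolised acyl Meldrum's acid, a stable acylketene precursor.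

Step 3
Reactants: 6 methyl 3-oxohexanoate
Product: 7 methyl (E)-3-(pyrrolidin-1-yl)hex-2-enoate
Conditions: pyrrolidine, toluene, reflux, Dean–Stark
Reagents that add atoms: pyrrolidine, C1CCNC1
Why: Condensation of a β-keto ester with a secondary amine (enamine formation), driven by azeotropic removal of water, should give the conjugated β-enamino ester.

Step 4
Reactants: 5 acyl Meldrum's acid; 7 methyl (E)-3-(pyrrolidin-1-yl)hex-2-enoate
Product: 9 methyl 6-{2-[3-(tert-butyldimethylsilyloxy)-4-methoxyphenyl]ethyl}-4-oxo-2-propyl-4H-pyran-3-carboxylate, via acylketene 8 (not isolated)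
Conditions: toluene, 100 °C, slow addition of 5
Reagents that add atoms: none
Why: Thermal fragmentation of 5 releases the acylketene, which is C-acylated by the nucleophilic α-carbon of the enamino ester, after which the enol oxygen displaces pyrrolidine (acylketene–enamine pyranone annulation); this fixes the ester on C4a and the propyl group on C8a without regiochemical ambiguity.

Step 5
Reactants: 9 methyl 6-{2-[3-(tert-butyldimethylsilyloxy)-4-methoxyphenyl]ethyl}-4-oxo-2-propyl-4H-pyran-3-carboxylate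
Product: 12 methyl 6-{2-[3-(tert-butyldimethylsilyloxy)-4-methoxyphenyl]ethyl}-4-oxo-2-[(E)-prop-1-en-1-yl]-4H-pyran-3-carboxylate, via selenide 10 (not isolated), via selenoxide 11 (not isolated)
Conditions: LiN(SiMe3)2, THF, −78 °C; PhSeBr; then mCPBA, CH2Cl2, −78 °C → rt
Reagents that add atoms: none
Why: The CH2 next to C8a is the most acidic site (vinylogous to both the C4 carbonyl and the ester), so lateral deprotonation and selenenylation should occur there, and selenoxide syn-elimination can only run towards the ethyl terminus to give the conjugated propenyl group, which is less prone to Michael addition than vinyl.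

Step 6
Reactants: 12 methyl 6-{2-[3-(tert-butyldimethylsilyloxy)-4-methoxyphenyl]ethyl}-4-oxo-2-[(E)-prop-1-en-1-yl]-4H-pyran-3-carboxylate
Product: 13 6-{2-[3-(tert-butyldimethylsilyloxy)-4-methoxyphenyl]ethyl}-3-(hydroxymethyl)-2-[(E)-prop-1-en-1-yl]-4H-pyran-4-one
Conditions: i-Bu2AlH (2.2 equiv), CH2Cl2, −78 °C; aq. potassium sodium tartrate work-up
Reagents that add atoms: none
Why: Low-temperature hydride reduction of the ester (1,2-addition) should give the primary alcohol while the pyranone carbonyl, a deactivated vinylogous ester, is left alone.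

Step 7
Reactants: 13 6-{2-[3-(tert-butyldimethylsilyloxy)-4-methoxyphenyl]ethyl}-3-(hydroxymethyl)-2-[(E)-prop-1-en-1-yl]-4H-pyran-4-one
Product: 14 6-{2-[3-(tert-butyldimethylsilyloxy)-4-methoxyphenyl]ethyl}-4-oxo-2-[(E)-prop-1-en-1-yl]-4H-pyran-3-carbaldehyde
Conditions: MnO2, CH2Cl2, rt
Reagents that add atoms: none
Why: The hydroxymethyl group on the sp2 carbon C4a is an allylic-type alcohol and should be oxidised selectively by MnO2 to the aldehyde.

Step 8
Reactants: 15 prop-2-yn-1-ol
Product: 16 triethyl(prop-2-yn-1-yloxy)silane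
Conditions: TESCl, imidazole, CH2Cl2, 0 °C
Reagents that add atoms: chlorotriethylsilane, CC[Si](Cl)(CC)CC
Why: Standard silylation of a primary alcohol.

Step 9
Reactants: 16 triethyl(prop-2-yn-1-yloxy)silane
Product: 17 triethyl{[(E)-3-(4,4,5,5-tetramethyl-1,3,2-dioxaborolan-2-yl)prop-2-en-1-yl]oxy}silane
Conditions: pinacolborane, Cp2Zr(H)Cl (5 mol %), Et3N (10 mol %), 60 °C
Reagents that add atoms: pinacolborane, CC1(C)OBOC1(C)C
Why: Zirconocene hydrochloride-catalysed syn-hydroboration of the terminal alkyne should give the (E)-alkenylboronate with boron on the terminal carbon.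

Step 10
Reactants: 17 triethyl{[(E)-3-(4,4,5,5-tetramethyl-1,3,2-dioxaborolan-2-yl)prop-2-en-1-yl]oxy}silane
Product: 18 triethyl{[(E)-3-(4,4,5,5-tetramethyl-1,3,2-dioxaborolan-2-yl)prop-1-en-1-yl]oxy}silane
Conditions: [Ir(cod)(PPh2Me)2]PF6 (2 mol %, pre-activated with H2), THF, rt
Reagents that add atoms: none
Why: Iridium hydride-catalysed olefin isomerisation (1,3-hydrogen shift) moves the double bond into conjugation with oxygen and should give the (E)-γ-silyloxyallylboronate.

Step 11
Reactants: 14 6-{2-[3-(tert-butyldimethylsilyloxy)-4-methoxyphenyl]ethyl}-4-oxo-2-[(E)-prop-1-en-1-yl]-4H-pyran-3-carbaldehyde; 18 triethyl{[(E)-3-(4,4,5,5-tetramethyl-1,3,2-dioxaborolan-2-yl)prop-1-en-1-yl]oxy}silane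
Product: 20 6-{2-[3-(tert-butyldimethylsilyloxy)-4-methoxyphenyl]ethyl}-3-[(1S,2R)-1-hydroxy-2-(triethylsilyloxy)but-3-en-1-yl]-2-[(E)-prop-1-en-1-yl]-4H-pyran-4-one, via pinacol borate 19 (not isolated)
Conditions: (R)-TRIP (5 mol %), 4 Å MS, toluene, −30 °C; aq. NaHCO3 work-up
Reagents that add atoms: none
Why: Chiral phosphoric acid-catalysed allylboration through a closed chair transition state: the (E)-γ-silyloxy group sits equatorial, which gives the anti C5/C6 relationship that becomes cis in ring B, and the catalyst, bound to the boronate oxygen and the formyl hydrogen, should direct attack to the re face, which sets C5 as S and with it C6.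

Step 12
Reactants: 20 6-{2-[3-(tert-butyldimethylsilyloxy)-4-methoxyphenyl]ethyl}-3-[(1S,2R)-1-hydroxy-2-(triethylsilyloxy)but-3-en-1-yl]-2-[(E)-prop-1-en-1-yl]-4H-pyran-4-one
Product: 21 6-{2-[3-(tert-butyldimethylsilyloxy)-4-methoxyphenyl]ethyl}-3-[(1S,2R)-1-(tert-butyldimethylsilyloxy)-2-(triethylsilyloxy)but-3-en-1-yl]-2-[(E)-prop-1-en-1-yl]-4H-pyran-4-one
Conditions: TBSOTf, 2,6-lutidine, CH2Cl2, −78 → 0 °C
Reagents that add atoms: tert-butyldimethylsilyl triflate, CC(C)(C)[Si](C)(C)OS(=O)(=O)C(F)(F)F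
Why: Silyl triflate with a hindered base should silylate the hindered C5 hydroxyl without moving the neighbouring triethylsilyl group.

Step 13
Reactants: 21 6-{2-[3-(tert-butyldimethylsilyloxy)-4-methoxyphenyl]ethyl}-3-[(1S,2R)-1-(tert-butyldimethylsilyloxy)-2-(triethylsilyloxy)but-3-en-1-yl]-2-[(E)-prop-1-en-1-yl]-4H-pyran-4-one
Product: 23 3-[(1S,2R)-1-(tert-butyldimethylsilyloxy)-2-hydroxybut-3-en-1-yl]-6-[2-(3-hydroxy-4-methoxyphenyl)ethyl]-2-[(E)-prop-1-en-1-yl]-4H-pyran-4-one, via phenol 22 (not isolated)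
Conditions: KHF2, MeOH, rt; then PPTS, rt
Reagents that add atoms: none
Why: Hydrogen difluoride cleaves the aryl silyl ether selectively (phenoxide is the better leaving group), and mild acid methanolysis then removes the triethylsilyl ether, which is far more labile than the secondary tert-butyldimethylsilyl ether; the fluoride stage comes first so that O6 stays blocked and no silyl shift from O5 can occur.

Step 14
Reactants: 23 3-[(1S,2R)-1-(tert-butyldimethylsilyloxy)-2-hydroxybut-3-en-1-yl]-6-[2-(3-hydroxy-4-methoxyphenyl)ethyl]-2-[(E)-prop-1-en-1-yl]-4H-pyran-4-one; 24 di-tert-butyl dicarbonate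
Product: 25 3-[(1S,2R)-2-(tert-butoxycarbonyloxy)-1-(tert-butyldimethylsilyloxy)but-3-en-1-yl]-6-{2-[3-(tert-butoxycarbonyloxy)-4-methoxyphenyl]ethyl}-2-[(E)-prop-1-en-1-yl]-4H-pyran-4-one
Conditions: DMAP, Et3N, CH2Cl2, 0 °C → rt
Reagents that add atoms: none
Why: DMAP-catalysed acylation should convert both the phenol and the allylic C6 hydroxyl into tert-butyl carbonates; the C6 carbonate is the tether for the key step and the aryl carbonate lowers the electron density of the guaiacyl ring so that it does not compete for the chlorine electrophile.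

Step 15
Reactants: 25 3-[(1S,2R)-2-(tert-butoxycarbonyloxy)-1-(tert-butyldimethylsilyloxy)but-3-en-1-yl]-6-{2-[3-(tert-butoxycarbonyloxy)-4-methoxyphenyl]ethyl}-2-[(E)-prop-1-en-1-yl]-4H-pyran-4-one
Product: 26 (5S,6R)-6-(tert-butoxycarbonyloxy)-2-{2-[3-(tert-butoxycarbonyloxy)-4-methoxyphenyl]ethyl}-5-(tert-butyldimethylsilyloxy)-5,6-dihydro-4H-chromen-4-one
Conditions: second-generation Hoveyda–Grubbs catalyst RuCl2(H2IMes)(=CH-C6H4-2-O-i-Pr) (5 mol %), CH2Cl2, 40 °C
Reagents that add atoms: none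
Why: Ring-closing metathesis: the ruthenium carbene should load on the terminal vinyl group and close onto the propenyl group, forming six-membered ring B with the C7=C8 double bond and releasing propene, with no stereocentre touched.

Step 16
Reactants: 26 (5S,6R)-6-(tert-butoxycarbonyloxy)-2-{2-[3-(tert-butoxycarbonyloxy)-4-methoxyphenyl]ethyl}-5-(tert-butyldimethylsilyloxy)-5,6-dihydro-4H-chromen-4-one
Product: 27 (5S,6R,7S,8R)-2-{2-[3-(tert-butoxycarbonyloxy)-4-methoxyphenyl]ethyl}-5-(tert-butyldimethylsilyloxy)-8-chloro-6,7-(carbonyldioxy)-5,6,7,8-tetrahydro-4H-chromen-4-one (6,7-cyclic carbonate)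
Conditions: t-BuOCl (1.2 equiv), 2,6-di-tert-butyl-4-methylpyridine (0.2 equiv), CH2Cl2, −40 → 0 °C, dark
Reagents that add atoms: tert-butyl hypochlorite, CC(C)(C)OCl
Why: Proposed new method: the hypochlorite should transfer its chlorine to C8 on the face opposite the O6 carbonate while the carbonyl oxygen of that carbonate attacks C7 from its own face in a nucleophile-assisted anti addition, after which the tert-butyl group is lost as isobutene to leave the cis-fused five-membered carbonate. The closest known reactions are the iodo- and bromocarbonate cyclisations of allylic and homoallylic tert-butyl carbonates and the chlorolactonisations and chlorocyclisations of carbamates with hypochlorite or N-chloro reagents; what is new is the chlorine electrophile on a carbonate nucleophile and the pyranone-conjugated alkene. The carbonate ring closes in the 5-exo-trig mode, the only one the three-atom tether allows without a bridged ring. C7 is set by the tether (oxygen delivered from O6, hence cis to O6 and O5) and C8 by the anti addition (chlorine trans to O7). The step needs regioselectivity, which the tether and the polarisation of the dienone system (nucleophile to the δ-carbon C7, electrophile to the γ-carbon C8) both favour; facial selectivity, which follows because only the face opposite the carbonate can be chlorinated with its assistance; and chemoselectivity over the arene, which the aryl carbonate provides.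

Step 17
Reactants: 27 (5S,6R,7S,8R)-8-chloro 6,7-cyclic carbonate
Product: 29 (5S,6R,7S,8S)-5-(tert-butyldimethylsilyloxy)-7,8-epoxy-6-hydroxy-2-[2-(3-hydroxy-4-methoxyphenyl)ethyl]-5,6,7,8-tetrahydro-4H-chromen-4-one, via chlorohydrin 28 (not isolated)
Conditions: K2CO3, MeOH, 0 °C
Reagents that add atoms: none
Why: Base methanolysis (transesterification) should cleave the cyclic and the aryl carbonate, and the C7 alkoxide, anti to the C8 chloride, then closes by intramolecular SN2 to the 7,8-epoxide on the face of O6 (inversion at C8, retention at C7); a silyl shift from O5 to O6 would be harmless because the silyl group is removed in the next step.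

Step 18
Reactants: 29 (5S,6R,7S,8S)-5-(tert-butyldimethylsilyloxy)-7,8-epoxy-6-hydroxy-2-[2-(3-hydroxy-4-methoxyphenyl)ethyl]-5,6,7,8-tetrahydro-4H-chromen-4-one
Product: 30 (5S,6S,7S,8S)-7,8-epoxy-5,6-dihydroxy-2-[2-(3-hydroxy-4-methoxyphenyl)ethyl]-5,6,7,8-tetrahydro-4H-chromen-4-one
Conditions: TBAF (1.0 M in THF), AcOH (1 equiv per fluoride), THF, 0 °C → rt
Reagents that add atoms: none
Why: Fluoride-mediated desilylation buffered with acetic acid should free the C5 hydroxyl without opening the epoxide; Payne rearrangement cannot intervene because O6 and the epoxide oxygen are cis, and taking the silyl group off before the epoxide is reopened lets the last step deliver the target directly.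

Step 19
Reactants: 30 (5S,6S,7S,8S)-7,8-epoxy-5,6-dihydroxy-2-[2-(3-hydroxy-4-methoxyphenyl)ethyl]-5,6,7,8-tetrahydro-4H-chromen-4-one
Product: 31 (5S,6S,7S,8R)-8-chloro-5,6,7-trihydroxy-2-[2-(3-hydroxy-4-methoxyphenyl)ethyl]-5,6,7,8-tetrahydro-4H-chromen-4-one
Conditions: HCl (4 M in 1,4-dioxane, 1.5 equiv), THF, −20 → 0 °C
Reagents that add atoms: hydrogen chloride, Cl
Why: Acid-promoted opening of the epoxide by chloride (hydrohalogenation of an epoxide) should occur at C8, the allylic carbon next to the C8a=C4a double bond and remote from the C6 carbinol, with inversion in the trans-diaxial sense, which places chlorine on C8 anti to O7 and leaves C5, C6 and C7 untouched.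

**Compound list**
1 | 3-(3-hydroxy-4-methoxyphenyl)propanoic acid | COc1ccc(CCC(=O)O)cc1O | starting material
2 | tert-butyldimethylsilyl 3-[3-(tert-butyldimethylsilyloxy)-4-methoxyphenyl]propanoate | COc1ccc(CCC(=O)O[Si](C)(C)C(C)(C)C)cc1O[Si](C)(C)C(C)(C)C | intermediate
3 | 3-[3-(tert-butyldimethylsilyloxy)-4-methoxyphenyl]propanoic acid | COc1ccc(CCC(=O)O)cc1O[Si](C)(C)C(C)(C)C | intermediate
4 | Meldrum's acid (2,2-dimethyl-1,3-dioxane-4,6-dione) | CC1(C)OC(=O)CC(=O)O1 | starting material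
5 | 5-{3-[3-(tert-butyldimethylsilyloxy)-4-methoxyphenyl]-1-hydroxypropylidene}-2,2-dimethyl-1,3-dioxane-4,6-dione | COc1ccc(CCC(O)=C2C(=O)OC(C)(C)OC2=O)cc1O[Si](C)(C)C(C)(C)C | intermediate
6 | methyl 3-oxohexanoate | CCCC(=O)CC(=O)OC | starting material
7 | methyl (E)-3-(pyrrolidin-1-yl)hex-2-enoate | CCC/C(N1CCCC1)=C\C(=O)OC | intermediate
8 | 5-[3-(tert-butyldimethylsilyloxy)-4-methoxyphenyl]-3-oxopent-1-en-1-one (acylketene) | COc1ccc(CCC(=O)C=C=O)cc1O[Si](C)(C)C(C)(C)C | intermediate
9 | methyl 6-{2-[3-(tert-butyldimethylsilyloxy)-4-methoxyphenyl]ethyl}-4-oxo-2-propyl-4H-pyran-3-carboxylate | CCCc1oc(CCc2ccc(OC)c(O[Si](C)(C)C(C)(C)C)c2)cc(=O)c1C(=O)OC | intermediate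
10 | methyl 6-{2-[3-(tert-butyldimethylsilyloxy)-4-methoxyphenyl]ethyl}-4-oxo-2-[1-(phenylselanyl)propyl]-4H-pyran-3-carboxylate (racemic at the selenium-bearing carbon) | CCC([Se]c1ccccc1)c1oc(CCc2ccc(OC)c(O[Si](C)(C)C(C)(C)C)c2)cc(=O)c1C(=O)OC | intermediate
11 | methyl 6-{2-[3-(tert-butyldimethylsilyloxy)-4-methoxyphenyl]ethyl}-4-oxo-2-[1-(phenylseleninyl)propyl]-4H-pyran-3-carboxylate | CCC([Se](=O)c1ccccc1)c1oc(CCc2ccc(OC)c(O[Si](C)(C)C(C)(C)C)c2)cc(=O)c1C(=O)OC | intermediate
12 | methyl 6-{2-[3-(tert-butyldimethylsilyloxy)-4-methoxyphenyl]ethyl}-4-oxo-2-[(E)-prop-1-en-1-yl]-4H-pyran-3-carboxylate | C/C=C/c1oc(CCc2ccc(OC)c(O[Si](C)(C)C(C)(C)C)c2)cc(=O)c1C(=O)OC | intermediate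
13 | 6-{2-[3-(tert-butyldimethylsilyloxy)-4-methoxyphenyl]ethyl}-3-(hydroxymethyl)-2-[(E)-prop-1-en-1-yl]-4H-pyran-4-one | C/C=C/c1oc(CCc2ccc(OC)c(O[Si](C)(C)C(C)(C)C)c2)cc(=O)c1CO | intermediate
14 | 6-{2-[3-(tert-butyldimethylsilyloxy)-4-methoxyphenyl]ethyl}-4-oxo-2-[(E)-prop-1-en-1-yl]-4H-pyran-3-carbaldehyde | C/C=C/c1oc(CCc2ccc(OC)c(O[Si](C)(C)C(C)(C)C)c2)cc(=O)c1C=O | intermediate
15 | prop-2-yn-1-ol | C#CCO | starting material
16 | triethyl(prop-2-yn-1-yloxy)silane | C#CCO[Si](CC)(CC)CC | intermediate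
17 | triethyl{[(E)-3-(4,4,5,5-tetramethyl-1,3,2-dioxaborolan-2-yl)prop-2-en-1-yl]oxy}silane | CC[Si](CC)(CC)OC/C=C/B1OC(C)(C)C(C)(C)O1 | intermediate
18 | triethyl{[(E)-3-(4,4,5,5-tetramethyl-1,3,2-dioxaborolan-2-yl)prop-1-en-1-yl]oxy}silane | CC[Si](CC)(CC)O/C=C/CB1OC(C)(C)C(C)(C)O1 | intermediate
19 | pinacol borate of 20 (boron on the C5 oxygen) | C/C=C/c1oc(CCc2ccc(OC)c(O[Si](C)(C)C(C)(C)C)c2)cc(=O)c1[C@H](OB1OC(C)(C)C(C)(C)O1)[C@H](O[Si](CC)(CC)CC)C=C | intermediate
20 | 6-{2-[3-(tert-butyldimethylsilyloxy)-4-methoxyphenyl]ethyl}-3-[(1S,2R)-1-hydroxy-2-(triethylsilyloxy)but-3-en-1-yl]-2-[(E)-prop-1-en-1-yl]-4H-pyran-4-one | C/C=C/c1oc(CCc2ccc(OC)c(O[Si](C)(C)C(C)(C)C)c2)cc(=O)c1[C@H](O)[C@H](O[Si](CC)(CC)CC)C=C | intermediate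
21 | 6-{2-[3-(tert-butyldimethylsilyloxy)-4-methoxyphenyl]ethyl}-3-[(1S,2R)-1-(tert-butyldimethylsilyloxy)-2-(triethylsilyloxy)but-3-en-1-yl]-2-[(E)-prop-1-en-1-yl]-4H-pyran-4-one | C/C=C/c1oc(CCc2ccc(OC)c(O[Si](C)(C)C(C)(C)C)c2)cc(=O)c1[C@H](O[Si](C)(C)C(C)(C)C)[C@H](O[Si](CC)(CC)CC)C=C | intermediate
22 | 3-[(1S,2R)-1-(tert-butyldimethylsilyloxy)-2-(triethylsilyloxy)but-3-en-1-yl]-6-[2-(3-hydroxy-4-methoxyphenyl)ethyl]-2-[(E)-prop-1-en-1-yl]-4H-pyran-4-one | C/C=C/c1oc(CCc2ccc(OC)c(O)c2)cc(=O)c1[C@H](O[Si](C)(C)C(C)(C)C)[C@H](O[Si](CC)(CC)CC)C=C | intermediate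
23 | 3-[(1S,2R)-1-(tert-butyldimethylsilyloxy)-2-hydroxybut-3-en-1-yl]-6-[2-(3-hydroxy-4-methoxyphenyl)ethyl]-2-[(E)-prop-1-en-1-yl]-4H-pyran-4-one | C/C=C/c1oc(CCc2ccc(OC)c(O)c2)cc(=O)c1[C@H](O[Si](C)(C)C(C)(C)C)[C@H](O)C=C | intermediate
24 | di-tert-butyl dicarbonate | CC(C)(C)OC(=O)OC(=O)OC(C)(C)C | starting material
25 | 3-[(1S,2R)-2-(tert-butoxycarbonyloxy)-1-(tert-butyldimethylsilyloxy)but-3-en-1-yl]-6-{2-[3-(tert-butoxycarbonyloxy)-4-methoxyphenyl]ethyl}-2-[(E)-prop-1-en-1-yl]-4H-pyran-4-one | C/C=C/c1oc(CCc2ccc(OC)c(OC(=O)OC(C)(C)C)c2)cc(=O)c1[C@H](O[Si](C)(C)C(C)(C)C)[C@H](OC(=O)OC(C)(C)C)C=C | intermediate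
26 | (5S,6R)-6-(tert-butoxycarbonyloxy)-2-{2-[3-(tert-butoxycarbonyloxy)-4-methoxyphenyl]ethyl}-5-(tert-butyldimethylsilyloxy)-5,6-dihydro-4H-chromen-4-one | COc1ccc(CCc2cc(=O)c3c(o2)C=C[C@@H](OC(=O)OC(C)(C)C)[C@H]3O[Si](C)(C)C(C)(C)C)cc1OC(=O)OC(C)(C)C | intermediate
27 | (5S,6R,7S,8R)-2-{2-[3-(tert-butoxycarbonyloxy)-4-methoxyphenyl]ethyl}-5-(tert-butyldimethylsilyloxy)-8-chloro-6,7-(carbonyldioxy)-5,6,7,8-tetrahydro-4H-chromen-4-one | COc1ccc(CCc2cc(=O)c3c(o2)[C@H](Cl)[C@H]4OC(=O)O[C@H]4[C@H]3O[Si](C)(C)C(C)(C)C)cc1OC(=O)OC(C)(C)C | intermediate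
28 | (5S,6R,7S,8R)-5-(tert-butyldimethylsilyloxy)-8-chloro-6,7-dihydroxy-2-[2-(3-hydroxy-4-methoxyphenyl)ethyl]-5,6,7,8-tetrahydro-4H-chromen-4-one | COc1ccc(CCc2cc(=O)c3c(o2)[C@H](Cl)[C@@H](O)[C@@H](O)[C@H]3O[Si](C)(C)C(C)(C)C)cc1O | intermediate
29 | (5S,6R,7S,8S)-5-(tert-butyldimethylsilyloxy)-7,8-epoxy-6-hydroxy-2-[2-(3-hydroxy-4-methoxyphenyl)ethyl]-5,6,7,8-tetrahydro-4H-chromen-4-one | COc1ccc(CCc2cc(=O)c3c(o2)[C@H]4O[C@H]4[C@@H](O)[C@H]3O[Si](C)(C)C(C)(C)C)cc1O | intermediate
30 | (5S,6S,7S,8S)-7,8-epoxy-5,6-dihydroxy-2-[2-(3-hydroxy-4-methoxyphenyl)ethyl]-5,6,7,8-tetrahydro-4H-chromen-4-one | COc1ccc(CCc2cc(=O)c3c(o2)[C@H]4O[C@H]4[C@@H](O)[C@H]3O)cc1O | intermediate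
31 | (5S,6S,7S,8R)-8-chloro-5,6,7-trihydroxy-2-[2-(3-hydroxy-4-methoxyphenyl)ethyl]-5,6,7,8-tetrahydro-4H-chromen-4-one | COc1ccc(CCc2cc(=O)c3c(o2)[C@H](Cl)[C@@H](O)[C@@H](O)[C@H]3O)cc1O | target

**Step count and risks**

Total: 19 steps. Longest linear sequence: 15 steps (1 → 3 → 5 → 9 → 12 → 13 → 14 → 20 → 21 → 23 → 25 → 26 → 27 → 29 → 30 → 31).

Step 16 (proposed new method). Chlorine transfer to the pyranone-conjugated, carbonate-flanked alkene may be slow, so that electrophilic substitution on the anisole ring or at C3 of the pyranone, or radical C–H chlorination, takes over; closure at C8 in place of C7 would give a bridged carbonate. The fallback uses known chemistry and sets out from 26. Iodocarbonate cyclisation with IBr in CH2Cl2/toluene at −78 °C, the established halocarbonate cyclisation of tert-butyl carbonates, should give the (5S,6R,7S,8R)-8-iodo 6,7-cyclic carbonate F1. K2CO3 in MeOH then cleaves both carbonates and the C7 alkoxide displaces iodide, so the sequence comes back to the route at epoxide 29. Chlorine then enters only as chloride in step 19.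

Step 11. Enantiofacial selectivity may be low, or addition slow, because the aldehyde is flanked by the C4 carbonyl and the propenyl group; isomerisation of the enol ether double bond of 18 would erode the anti selectivity. The fallback sets out from alcohol 13. Iridium-catalysed transfer-hydrogenative anti-(acyloxy)allylation with prop-2-ene-1,1-diyl dibenzoate ([Ir(cod)Cl]2, a SEGPHOS-type bisphosphine chosen for the (1S,2R) adduct, 4-cyano-3-nitrobenzoic acid, K3PO4, THF, 90 °C) forms the C5–C6 bond directly from the alcohol oxidation level and should give the anti hydroxy benzoate F2. TBSOTf and 2,6-lutidine convert it into the C5 silyl ether F3. K2CO3 in MeOH removes the benzoate and the aryl silyl ether, and the sequence comes back to the route at diol 23.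

Step 19. Adventitious water or the solvent may open the epoxide in place of chloride, attack may occur at C7, or the free C5 hydroxyl, which sits on a carbon whose cation is stabilised through the C4a=C8a enol ether, may ionise in acid. The fallback sets out from 30. 2,2-Dimethoxypropane and PPTS in acetone should tie the cis-5,6-diol up as the (5S,6S,7S,8S)-epoxy acetonide F4, which masks C5 and makes the substrate soluble in aprotic media. Pyridinium chloride in dry CH2Cl2 then delivers chloride to the allylic C8 under non-ionising conditions and should give the (5S,6R,7S,8R)-chlorohydrin acetonide F5. Aqueous acetic acid removes the acetonide, and the sequence comes back to the route at 31.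

**Further compounds**
F1 | step 16 | (5S,6R,7S,8R)-2-{2-[3-(tert-butoxycarbonyloxy)-4-methoxyphenyl]ethyl}-5-(tert-butyldimethylsilyloxy)-8-iodo-6,7-(carbonyldioxy)-5,6,7,8-tetrahydro-4H-chromen-4-one | COc1ccc(CCc2cc(=O)c3c(o2)[C@H](I)[C@H]4OC(=O)O[C@H]4[C@H]3O[Si](C)(C)C(C)(C)C)cc1OC(=O)OC(C)(C)C
F2 | step 11 | (1S,2R)-1-{6-[2-(3-(tert-butyldimethylsilyloxy)-4-methoxyphenyl)ethyl]-4-oxo-2-[(E)-prop-1-en-1-yl]-4H-pyran-3-yl}-1-hydroxybut-3-en-2-yl benzoate | C/C=C/c1oc(CCc2ccc(OC)c(O[Si](C)(C)C(C)(C)C)c2)cc(=O)c1[C@H](O)[C@H](OC(=O)c1ccccc1)C=C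
F3 | step 11 | (1S,2R)-1-{6-[2-(3-(tert-butyldimethylsilyloxy)-4-methoxyphenyl)ethyl]-4-oxo-2-[(E)-prop-1-en-1-yl]-4H-pyran-3-yl}-1-(tert-butyldimethylsilyloxy)but-3-en-2-yl benzoate | C/C=C/c1oc(CCc2ccc(OC)c(O[Si](C)(C)C(C)(C)C)c2)cc(=O)c1[C@H](O[Si](C)(C)C(C)(C)C)[C@H](OC(=O)c1ccccc1)C=C
F4 | step 19 | (5S,6S,7S,8S)-7,8-epoxy-2-[2-(3-hydroxy-4-methoxyphenyl)ethyl]-5,6-(isopropylidenedioxy)-5,6,7,8-tetrahydro-4H-chromen-4-one | COc1ccc(CCc2cc(=O)c3c(o2)[C@H]4O[C@H]4[C@H]5OC(C)(C)O[C@@H]35)cc1O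
F5 | step 19 | (5S,6R,7S,8R)-8-chloro-7-hydroxy-2-[2-(3-hydroxy-4-methoxyphenyl)ethyl]-5,6-(isopropylidenedioxy)-5,6,7,8-tetrahydro-4H-chromen-4-one | COc1ccc(CCc2cc(=O)c3c(o2)[C@H](Cl)[C@@H](O)[C@H]4OC(C)(C)O[C@@H]34)cc1O
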